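**Plan**
- **Enabling feature:** the target is a 7,4'-dioxygenated isoflavanone, and both C5 units sit ortho to a phenolic oxygen. The open prenyl group is at C8 beside O7 on ring A, and the C5 bridge of ring D spans C3' and O4' on ring B. Each position is where an O-to-C sigmatropic shift would place the unit.
- **Cuts:** ring C is first taken back to the isoflavone and ring D to the chromene. Then C8–CH2 (prenyl), C3'–CH and O4'–CMe2 (ring D) are cut in one operation, giving a daidzein bis-ether with 1,1-dimethylallyl on O7 and 1,1-dimethylpropargyl on O4'. The two ether O–C bonds are cut last.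
- **Forward order:** rings A, B and C come with daidzein. O7 and then O4' are etherified, with the first alkyne semihydrogenated in between. Ring D closes in the heating of step 4 and is saturated afterwards.
- **Stereochemistry:** the only stereocentre, C3 (R), is set by the catalyst. Transfer hydrogenation with RuCl[(R,R)-TsDPEN](p-cymene) under dynamic kinetic resolution gives the cis (3R,4R) isoflavan-4-ol. A base-free oxidation then removes the helper centre C4, and a TIPS group on O7 guards the phenol meanwhile.

Key step: step 4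

Assumption: C3 of the target reads as R (C4 > C2 > C1' > H), and the sense of induction of the (R,R) catalyst is taken from the aryl ketone rule, (R,R) giving the (R) carbinol.

**Step 1**
Reactants: 1 daidzein; 2 3-chloro-3-methylbut-1-yne
Product: 3 3-(4-hydroxyphenyl)-7-[(2-methylbut-3-yn-2-yl)oxy]-4H-chromen-4-one
Conditions: DBU (1.05 equiv), CuCl2·2H2O (1 mol %), DMF–MeCN, 0 °C to rt
Reagents that add atoms: none
Why: Copper-catalysed propargylic etherification (a Williamson-type O-alkylation through a copper allenylidene) should occur only at O7, because one equivalent of base ionises the 7-OH, which is para to the C4 carbonyl and clearly more acidic than the 4'-OH.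

**Step 2**
Reactants: 3 3-(4-hydroxyphenyl)-7-[(2-methylbut-3-yn-2-yl)oxy]-4H-chromen-4-one
Product: 4 3-(4-hydroxyphenyl)-7-[(2-methylbut-3-en-2-yl)oxy]-4H-chromen-4-one
Conditions: H2 (1 atm, stopped after 1 equiv), Pd/CaCO3 poisoned with Pb(OAc)2, quinoline, EtOAc, rt
Reagents that add atoms: none
Why: Lindlar semihydrogenation should stop the terminal alkyne at the vinyl stage, and the poisoned catalyst leaves the pyranone C2=C3 bond, the tertiary ether and the free 4'-phenol alone.

**Step 3**
Reactants: 4 3-(4-hydroxyphenyl)-7-[(2-methylbut-3-en-2-yl)oxy]-4H-chromen-4-one; 2 3-chloro-3-methylbut-1-yne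
Product: 5 7-[(2-methylbut-3-en-2-yl)oxy]-3-{4-[(2-methylbut-3-yn-2-yl)oxy]phenyl}-4H-chromen-4-one
Conditions: DBU (1.3 equiv), CuCl2·2H2O (1 mol %), MeCN, 0 °C to rt
Reagents that add atoms: none
Why: The same copper-catalysed propargylic etherification now meets a single phenol, and its low temperature and basic medium suit the tertiary allyl ether, which is acid-labile and rearranges only well above 100 °C.

**Step 4**
Reactants: 5 7-[(2-methylbut-3-en-2-yl)oxy]-3-{4-[(2-methylbut-3-yn-2-yl)oxy]phenyl}-4H-chromen-4-one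
Product: 11 7-hydroxy-8-(3-methylbut-2-enyl)-3-(2,2-dimethyl-2H-chromen-6-yl)-4H-chromen-4-one, via C8 cyclohexadienone 6 (not isolated), via 8-prenylphenol propargyl ether 7 (not isolated), via ring B allenyl dienone 8 (not isolated), via 3'-allenylphenol 9 (not isolated), via ring B o-quinone methide 10 (not isolated)
Conditions: PhNEt2 (degassed), Ar, 130 °C, then 190 °C, one flask
Reagents that add atoms: none
Why: Near 130 °C the tertiary allyl ether undergoes the aromatic Claisen rearrangement, a chair-like (3,3) shift with allyl inversion that bonds the CH2 terminus to C8 (6), and tautomerisation gives the o-prenylphenol 7. Near 190 °C the tertiary propargyl ether follows with a propargyl Claisen shift that forms C3'–CH (8), enolisation to 9, and a 1,5-hydrogen shift from O4'–H to the central allene carbon, which gives the (Z)-o-quinone methide 10. Ring D closes by a thermally allowed disrotatory oxa-6π electrocyclisation of 10, which forms O4'–CMe2 and restores the aromaticity of ring B. The closest known reaction types are the rearrangement of 7-(1,1-dimethylallyloxy)coumarins and chromones to 8-prenylphenols and the thermal chromene synthesis from aryl 1,1-dimethylpropargyl ethers, here merely run in one flask. No stereocentre persists, and the one selectivity needed, C8 over C6, is secured by the higher C7–C8 π-bond order of the benzo ring fused to the pyranone, while C3' and C5' are equivalent. The basic solvent suppresses acid-induced loss of isoprene and cyclisation of the 7-OH onto the prenyl group, and the temperature ramp lets the more labile ether react before the temperature needed for ring D is reached.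

**Step 5**
Reactants: 11 7-hydroxy-8-(3-methylbut-2-enyl)-3-(2,2-dimethyl-2H-chromen-6-yl)-4H-chromen-4-one
Product: 12 3-(2,2-dimethyl-2H-chromen-6-yl)-8-(3-methylbut-2-enyl)-7-(triisopropylsilyloxy)-4H-chromen-4-one
Conditions: TIPSCl, imidazole, DMF, rt
Reagents that add atoms: triisopropylsilyl chloride, CC(C)[Si](Cl)(C(C)C)C(C)C
Why: Standard phenol silylation (silyl ether protection) caps the acidic 7-OH, so that later steps meet neither an oxidisable phenol nor a p-hydroxybenzyl alcohol that can ionise, and the bulky group also screens the neighbouring prenyl alkene.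

**Step 6**
Reactants: 12 3-(2,2-dimethyl-2H-chromen-6-yl)-8-(3-methylbut-2-enyl)-7-(triisopropylsilyloxy)-4H-chromen-4-one
Product: 13 3-(2,2-dimethylchroman-6-yl)-8-(3-methylbut-2-enyl)-7-(triisopropylsilyloxy)-4H-chromen-4-one
Conditions: H2 (1 atm), RhCl(PPh3)3 (10 mol %), PhMe–EtOH 1:1, rt
Reagents that add atoms: none
Why: Homogeneous hydrogenation with RhCl(PPh3)3 depends on alkene coordination and takes cis-disubstituted alkenes much faster than trisubstituted ones, so the ring D alkene should be saturated while the prenyl alkene (trisubstituted, wedged between O1 and the OTIPS group) and the trisubstituted C2=C3 bond of ring C remain.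

**Step 7**
Reactants: 13 3-(2,2-dimethylchroman-6-yl)-8-(3-methylbut-2-enyl)-7-(triisopropylsilyloxy)-4H-chromen-4-one
Product: 15 (3R,4R)-3-(2,2-dimethylchroman-6-yl)-8-(3-methylbut-2-enyl)-7-(triisopropylsilyloxy)chroman-4-ol (cis), via racemising isoflavanone 14 (not isolated)
Conditions: RuCl[(R,R)-TsDPEN](p-cymene) (5 mol %), HCO2H–Et3N 1:1, EtOAc, 40 °C
Reagents that add atoms: none
Why: This is a Noyori–Ikariya asymmetric transfer hydrogenation run as a cascade with dynamic kinetic resolution, in which Ru–H first adds 1,4 to the pyranone to give 14, Et3N keeps C3 of 14 racemising through the enol, and the (R,R) catalyst reduces only the (3R) ketone, fixing C4 as R by the aryl ketone rule and delivering hydride anti to the C3 aryl group, so that the cis (3R,4R) alcohol should result while prenyl group, chroman and TIPS ether are inert to this outer-sphere hydride transfer.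

**Step 8**
Reactants: 15 (3R,4R)-3-(2,2-dimethylchroman-6-yl)-8-(3-methylbut-2-enyl)-7-(triisopropylsilyloxy)chroman-4-ol
Product: 16 (3R)-3-(2,2-dimethylchroman-6-yl)-8-(3-methylbut-2-enyl)-7-(triisopropylsilyloxy)chroman-4-one
Conditions: Dess–Martin periodinane, CH2Cl2, 0 °C to rt
Reagents that add atoms: none
Why: The Dess–Martin oxidation works without base and at or below room temperature, so the C4 carbinol should become the ketone without enolisation and C3 keeps its R configuration, the alkene and the silyl ether being inert.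

**Step 9**
Reactants: 16 (3R)-3-(2,2-dimethylchroman-6-yl)-8-(3-methylbut-2-enyl)-7-(triisopropylsilyloxy)chroman-4-one
Product: 17 (3R)-7-hydroxy-3-(2,2-dimethylchroman-6-yl)-8-(3-methylbut-2-enyl)chroman-4-one
Conditions: HF·pyridine, THF, 0 °C (polyethylene flask), pH 7 buffer work-up
Reagents that add atoms: none
Why: Fluoride-induced desilylation is fast here because the departing phenoxide is para to the C4 ketone, and the weakly acidic HF·pyridine medium holds neither a base able to enolise C3 nor an acid able to protonate the prenyl alkene, so the (3R) phenol should be released intact.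

**Compound list**
1 | daidzein | O=c1c(-c2ccc(O)cc2)coc2cc(O)ccc12 | starting material
2 | 3-chloro-3-methylbut-1-yne | C#CC(C)(C)Cl | starting material
3 | 3-(4-hydroxyphenyl)-7-[(2-methylbut-3-yn-2-yl)oxy]-4H-chromen-4-one | C#CC(C)(C)Oc1ccc2c(c1)occ(-c1ccc(O)cc1)c2=O | intermediate
4 | 3-(4-hydroxyphenyl)-7-[(2-methylbut-3-en-2-yl)oxy]-4H-chromen-4-one | C=CC(C)(C)Oc1ccc2c(c1)occ(-c1ccc(O)cc1)c2=O | intermediate
5 | 7-[(2-methylbut-3-en-2-yl)oxy]-3-{4-[(2-methylbut-3-yn-2-yl)oxy]phenyl}-4H-chromen-4-one | C=CC(C)(C)Oc1ccc2c(c1)occ(-c1ccc(OC(C)(C)C#C)cc1)c2=O | intermediate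
6 | 8-(3-methylbut-2-enyl)-3-{4-[(2-methylbut-3-yn-2-yl)oxy]phenyl}-8H-chromene-4,7-dione (racemic, transient) | CC(C)=CCC1C(=O)C=CC2=C1OC=C(c1ccc(OC(C)(C)C#C)cc1)C2=O | intermediate
7 | 7-hydroxy-8-(3-methylbut-2-enyl)-3-{4-[(2-methylbut-3-yn-2-yl)oxy]phenyl}-4H-chromen-4-one | CC(C)=CCc1c(O)ccc2c1occ(-c1ccc(OC(C)(C)C#C)cc1)c2=O | intermediate
8 | 7-hydroxy-8-(3-methylbut-2-enyl)-3-[3-(3-methylbuta-1,2-dienyl)-4-oxocyclohexa-1,5-dienyl]-4H-chromen-4-one (racemic, transient) | CC(C)=CCc1c(O)ccc2c1occ(C1=CC(C=C=C(C)C)C(=O)C=C1)c2=O | intermediate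
9 | 7-hydroxy-3-[4-hydroxy-3-(3-methylbuta-1,2-dienyl)phenyl]-8-(3-methylbut-2-enyl)-4H-chromen-4-one | CC(C)=CCc1c(O)ccc2c1occ(-c1ccc(O)c(C=C=C(C)C)c1)c2=O | intermediate
10 | 7-hydroxy-3-[(3Z)-3-(3-methylbut-2-enylidene)-4-oxocyclohexa-1,5-dienyl]-8-(3-methylbut-2-enyl)-4H-chromen-4-one | CC(C)=CCc1c(O)ccc2c1occ(C1=C/C(=C/C=C(C)C)C(=O)C=C1)c2=O | intermediate
11 | 7-hydroxy-8-(3-methylbut-2-enyl)-3-(2,2-dimethyl-2H-chromen-6-yl)-4H-chromen-4-one | CC(C)=CCc1c(O)ccc2c1occ(-c1ccc3c(c1)C=CC(C)(C)O3)c2=O | intermediate
12 | 3-(2,2-dimethyl-2H-chromen-6-yl)-8-(3-methylbut-2-enyl)-7-(triisopropylsilyloxy)-4H-chromen-4-one | CC(C)=CCc1c(O[Si](C(C)C)(C(C)C)C(C)C)ccc2c1occ(-c1ccc3c(c1)C=CC(C)(C)O3)c2=O | intermediate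
13 | 3-(2,2-dimethylchroman-6-yl)-8-(3-methylbut-2-enyl)-7-(triisopropylsilyloxy)-4H-chromen-4-one | CC(C)=CCc1c(O[Si](C(C)C)(C(C)C)C(C)C)ccc2c1occ(-c1ccc3c(c1)CCC(C)(C)O3)c2=O | intermediate
14 | 3-(2,2-dimethylchroman-6-yl)-8-(3-methylbut-2-enyl)-7-(triisopropylsilyloxy)chroman-4-one (C3 racemising) | CC(C)=CCc1c(O[Si](C(C)C)(C(C)C)C(C)C)ccc2c1OCC(c1ccc3c(c1)CCC(C)(C)O3)C2=O | intermediate
15 | (3R,4R)-3-(2,2-dimethylchroman-6-yl)-8-(3-methylbut-2-enyl)-7-(triisopropylsilyloxy)chroman-4-ol | CC(C)=CCc1c(O[Si](C(C)C)(C(C)C)C(C)C)ccc2c1OC[C@@H](c1ccc3c(c1)CCC(C)(C)O3)[C@H]2O | intermediate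
16 | (3R)-3-(2,2-dimethylchroman-6-yl)-8-(3-methylbut-2-enyl)-7-(triisopropylsilyloxy)chroman-4-one | CC(C)=CCc1c(O[Si](C(C)C)(C(C)C)C(C)C)ccc2c1OC[C@@H](c1ccc3c(c1)CCC(C)(C)O3)C2=O | intermediate
17 | (3R)-7-hydroxy-3-(2,2-dimethylchroman-6-yl)-8-(3-methylbut-2-enyl)chroman-4-one | CC(C)=CCc1c(O)ccc2c1OC[C@@H](c1ccc3c(c1)CCC(C)(C)O3)C2=O | target

**Total step count:** 9. **Longest linear sequence:** 9 steps, from 1.

**Steps most likely to fail**

**Step 4.** Three things may go wrong. The tertiary allyl ether may fragment with loss of isoprene in competition with the shift. Part of the migration may go to C6. The free prenylphenol may decay slowly during the hold at 190 °C.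

The fallback sets out from 5 and divides the work between two differently driven closures. Compound 5 is heated only to 130 °C in PhNEt2, and 7 is isolated. TIPSCl and imidazole convert it into the 7-O-TIPS 8-prenyl 4'-O-(1,1-dimethylpropargyl) isoflavone F1. Ring D is then closed at room temperature by Ph3PAuNTf2-catalysed 6-endo hydroarylation of the alkyne in CH2Cl2. This metal-catalysed closure replaces the pericyclic sequence and forms the same C3'–CH bond. Its product is 12, where the route is rejoined.

**Step 6.** Discrimination between the two alkenes may be lost, through slow uptake at the ring D alkene next to the quaternary carbon and creeping saturation of the prenyl group. Stray reduction of C2=C3 would be harmless, since it leads to 14.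

The fallback runs the two rearrangements one after the other, so that ring D is saturated before any prenyl alkene exists. It sets out from 1 and proceeds as follows:
- BnBr and K2CO3 in DMF give 7-O-benzyldaidzein F2.
- Compound 2, DBU and CuCl2·2H2O give its 4'-O-(1,1-dimethylpropargyl) ether F3.
- Heating in PhNEt2 at 190 °C gives the 7-benzyloxy chromene isoflavone F4.
- H2 over Pd/C in EtOAc saturates ring D and cleaves the benzyl ether, giving 7-hydroxy-3-(2,2-dimethylchroman-6-yl)chromen-4-one F5.
- Etherification with 2 as in step 1 gives the 7-O-(1,1-dimethylpropargyl) ether F6.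
- Semihydrogenation over Pd/CaCO3 poisoned with Pb(OAc)2 gives the 7-O-(1,1-dimethylallyl) ether F7.
- Claisen rearrangement at 130 °C in PhNEt2 gives the 7-hydroxy-8-prenyl chroman isoflavone F8.
- TIPSCl and imidazole bring the material back to the route at 13.

**Step 7.** The 1,4-hydride transfer to the electron-rich, 8-substituted pyranone may stall, and the silyl group may erode during a long reaction.

The fallback sets out from 13 and removes the conjugate reduction from the catalytic step. LiBH(s-Bu)3 in THF at −78 °C, a known 1,4-reduction of isoflavones, gives 14, which is isolated as the racemate after a buffered quench. The ruthenium catalyst of step 7 then only has to reduce the ketone under dynamic kinetic resolution, and the route is rejoined at 15.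

**Further compounds**
F1 | step 4 | 8-(3-methylbut-2-enyl)-3-{4-[(2-methylbut-3-yn-2-yl)oxy]phenyl}-7-(triisopropylsilyloxy)-4H-chromen-4-one | CC(C)=CCc1c(O[Si](C(C)C)(C(C)C)C(C)C)ccc2c1occ(-c1ccc(OC(C)(C)C#C)cc1)c2=O
F2 | step 6 | 7-benzyloxy-3-(4-hydroxyphenyl)-4H-chromen-4-one | O=c1c(-c2ccc(O)cc2)coc2cc(OCc3ccccc3)ccc12
F3 | step 6 | 7-benzyloxy-3-{4-[(2-methylbut-3-yn-2-yl)oxy]phenyl}-4H-chromen-4-one | C#CC(C)(C)Oc1ccc(-c2coc3cc(OCc4ccccc4)ccc3c2=O)cc1
F4 | step 6 | 7-benzyloxy-3-(2,2-dimethyl-2H-chromen-6-yl)-4H-chromen-4-one | CC1(C)C=Cc2cc(-c3coc4cc(OCc5ccccc5)ccc4c3=O)ccc2O1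
F5 | step 6 | 7-hydroxy-3-(2,2-dimethylchroman-6-yl)-4H-chromen-4-one | CC1(C)CCc2cc(-c3coc4cc(O)ccc4c3=O)ccc2O1
F6 | step 6 | 3-(2,2-dimethylchroman-6-yl)-7-[(2-methylbut-3-yn-2-yl)oxy]-4H-chromen-4-one | C#CC(C)(C)Oc1ccc2c(c1)occ(-c1ccc3c(c1)CCC(C)(C)O3)c2=O
F7 | step 6 | 3-(2,2-dimethylchroman-6-yl)-7-[(2-methylbut-3-en-2-yl)oxy]-4H-chromen-4-one | C=CC(C)(C)Oc1ccc2c(c1)occ(-c1ccc3c(c1)CCC(C)(C)O3)c2=O
F8 | step 6 | 7-hydroxy-3-(2,2-dimethylchroman-6-yl)-8-(3-methylbut-2-enyl)-4H-chromen-4-one | CC(C)=CCc1c(O)ccc2c1occ(-c1ccc3c(c1)CCC(C)(C)O3)c2=O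
F0 | step 7 | none | none
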